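**Plan**
- Retrosynthesis: the two ring hydroxyls are removed first, the quinone oxygens are traced back to one phenol per ring, and the tether is then cut at both benzylic positions, C1=C2 and C13=C14 (C1 and C14 are the chain carbons bonded to the rings).
- Enabling feature: C1 and C14 are each the former formyl carbon of the same arene aldehyde, C2–C13 is an unbranched twelve-carbon unit, and the two six-membered rings are identical, so one C12 bis-ylide can take up two molecules of a single aldehyde.
- Forward: the bis-phosphonium salt is made, then both rings are joined to the chain in one flask. No ring is formed at any stage; both carbocycles arrive intact with the aldehyde.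
- Ring finishing: hydrogenation, removal of one methyl per ring, Teuber oxidation to the methoxy-methyl-quinone, nucleophilic epoxidation of the only CH-bearing ring double bond, and acid isomerisation to the hydroxyquinone.
- Stereochemistry: the target has no stereocentre and no stereogenic double bond. The Wittig alkene geometry is erased by hydrogenation and the oxirane stereocentres are erased in the last step.

Key step: step 2

Remarks: aldehyde 4 is taken as a purchased compound. Compound 6 is drawn as the (Z,Z) isomer expected from a non-stabilised ylide; any E isomer is carried along. Compound 10 is expected as a mixture of diastereomers (each oxirane cis-fused and racemic), all converging on 11. Steps 1 and 2 each consume two molecules of one component per molecule of the chain unit; the second molecule is entered on the line for reagents that add atoms.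

Step 1
Reactants: 1 1,12-dibromododecane; 2 triphenylphosphine (first of two molecules)
Product: 3 dodecane-1,12-diylbis(triphenylphosphonium) dibromide
Conditions: PPh3 (2.2 equiv in all), DMF, 120 °C; precipitate with Et2O, dry under vacuum
Reagents that add atoms: triphenylphosphine 2 (second molecule, one per C–Br end), c1ccc(cc1)P(c1ccccc1)c1ccccc1
Why: Twofold SN2 quaternisation of a phosphine by an unhindered primary dibromide, which under forcing conditions should go to completion at both ends and deliver a salt that is freed from excess phosphine by trituration.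

Step 2
Reactants: 3 dodecane-1,12-diylbis(triphenylphosphonium) dibromide; 4 3,5-dimethoxy-4-methylbenzaldehyde (first of two molecules)
Product: 6 (1Z,13Z)-1,14-bis(3,5-dimethoxy-4-methylphenyl)tetradeca-1,13-diene, via bis-ylide 5 (not isolated)
Conditions: NaN(SiMe3)2 (2.1 equiv), THF, 0 °C; then 4 (2.3 equiv in all), −78 °C to rt
Reagents that add atoms: 3,5-dimethoxy-4-methylbenzaldehyde 4 (second molecule, one per ylide end), COc1cc(C=O)cc(OC)c1C
Why: This is a Wittig olefination run twice on one linchpin: NaN(SiMe3)2 removes one α-proton at each phosphonium end to give the non-stabilised bis-ylide 5, each ylide carbon adds to the formyl carbon of one molecule of 4, and the four-membered P–O adduct collapses with loss of Ph3P=O, creating C1=C2 and C13=C14. The closest known reaction type is the olefination of aromatic aldehydes with ylides derived from α,ω-alkanediylbis(triphenylphosphonium) salts. No ring is closed and no stereocentre is created; the Z geometry expected from a lithium-free non-stabilised ylide under kinetic control is of no consequence because both alkenes are saturated in step 3. The selectivity required is complete reaction at both termini instead of mono-olefination, and it is secured by the ten methylene groups that keep the two ylide ends electronically independent, by the small excess of the non-enolisable aldehyde 4, and by adding 4 to the preformed bis-ylide.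

Step 3
Reactants: 6 (1Z,13Z)-1,14-bis(3,5-dimethoxy-4-methylphenyl)tetradeca-1,13-diene
Product: 7 1,14-bis(3,5-dimethoxy-4-methylphenyl)tetradecane
Conditions: H2 (1 atm), 10% Pd/C, EtOAc, rt
Reagents that add atoms: none
Why: Heterogeneous catalytic hydrogenation of 1,2-disubstituted styrene-type alkenes is fast at ambient pressure, while the arene rings and aryl methyl ethers are untouched, so both geometric isomers converge on one saturated tether.

Step 4
Reactants: 7 1,14-bis(3,5-dimethoxy-4-methylphenyl)tetradecane
Product: 8 5,5'-(tetradecane-1,14-diyl)bis(3-methoxy-2-methylphenol)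
Conditions: NaSC2H5 (6 equiv), DMF, 140 °C; then aq. HCl
Reagents that add atoms: none
Why: Nucleophilic aryl methyl ether cleavage by SN2 attack of ethanethiolate on an O-methyl carbon; the phenoxide formed deactivates the second methoxy group of the same ring, so each ring should lose exactly one methyl, and the two methoxy groups of a ring are equivalent, so no regiochemical question arises.

Step 5
Reactants: 8 5,5'-(tetradecane-1,14-diyl)bis(3-methoxy-2-methylphenol)
Product: 9 5,5'-(tetradecane-1,14-diyl)bis(3-methoxy-2-methylcyclohexa-2,5-diene-1,4-dione)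
Conditions: (KSO3)2NO (6 equiv), KH2PO4, H2O/CH2Cl2, cat. methyltrioctylammonium chloride, rt
Reagents that add atoms: dipotassium nitrosodisulfonate (KSO3)2NO (Fremy's salt), [K+].[K+].[O]N(S(=O)(=O)[O-])S(=O)(=O)[O-]
Why: Teuber oxidation of a phenol with a free para position: the nitrosodisulfonate radical removes the phenolic hydrogen and a second equivalent transfers oxygen to the para carbon (the ring CH between the methoxy group and the chain) to give the para-quinone, the same change that converts 3-methoxy-5-alkylphenols into 2-methoxy-6-alkyl-1,4-benzoquinones.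

Step 6
Reactants: 9 5,5'-(tetradecane-1,14-diyl)bis(3-methoxy-2-methylcyclohexa-2,5-diene-1,4-dione)
Product: 10 1,1'-(tetradecane-1,14-diyl)bis(3-methoxy-4-methyl-7-oxabicyclo[4.1.0]hept-3-ene-2,5-dione)
Conditions: 30% aq. H2O2, Na2CO3, THF/H2O, 0 °C
Reagents that add atoms: hydrogen peroxide (one molecule per ring), OO
Why: Weitz–Scheffer nucleophilic epoxidation, in which hydroperoxide adds to the unsubstituted ring CH and the enolate closes onto oxygen; the trisubstituted C(chain)=CH bond should react in preference to the tetrasubstituted, electron-rich C(OMe)=C(Me) vinylogous ester, and the new oxirane stereocentres (cis-fused by necessity, formed without control) are destroyed in step 7.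

Step 7
Reactants: 10 1,1'-(tetradecane-1,14-diyl)bis(3-methoxy-4-methyl-7-oxabicyclo[4.1.0]hept-3-ene-2,5-dione)
Product: 11 3,3'-(tetradecane-1,14-diyl)bis(2-hydroxy-5-methoxy-6-methylcyclohexa-2,5-diene-1,4-dione)
Conditions: conc. H2SO4 on SiO2, CH2Cl2, rt
Reagents that add atoms: none
Why: Acid-catalysed isomerisation of a 2,3-epoxy-1,4-dione to a 2-hydroxy-1,4-quinone (the reaction that turns 2-methyl-1,4-naphthoquinone oxide into phthiocol), in which the oxirane C–O bond at the chain-bearing carbon breaks and the only oxirane proton is lost, so the hydroxyl can end up only on the former CH carbon next to the chain.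

**Compound list**
1 | 1,12-dibromododecane | BrCCCCCCCCCCCCBr | starting material
2 | triphenylphosphine | c1ccc(cc1)P(c1ccccc1)c1ccccc1 | starting material
3 | dodecane-1,12-diylbis(triphenylphosphonium) dibromide | [Br-].[Br-].c1ccc(cc1)[P+](CCCCCCCCCCCC[P+](c1ccccc1)(c1ccccc1)c1ccccc1)(c1ccccc1)c1ccccc1 | intermediate
4 | 3,5-dimethoxy-4-methylbenzaldehyde | COc1cc(C=O)cc(OC)c1C | starting material
5 | dodecane-1,12-diylidenebis(triphenylphosphorane), the bis-ylide | c1ccc(cc1)P(=CCCCCCCCCCCC=P(c1ccccc1)(c1ccccc1)c1ccccc1)(c1ccccc1)c1ccccc1 | intermediate
6 | (1Z,13Z)-1,14-bis(3,5-dimethoxy-4-methylphenyl)tetradeca-1,13-diene | COc1cc(/C=C\CCCCCCCCCC/C=C\c2cc(OC)c(C)c(OC)c2)cc(OC)c1C | intermediate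
7 | 1,14-bis(3,5-dimethoxy-4-methylphenyl)tetradecane | COc1cc(CCCCCCCCCCCCCCc2cc(OC)c(C)c(OC)c2)cc(OC)c1C | intermediate
8 | 5,5'-(tetradecane-1,14-diyl)bis(3-methoxy-2-methylphenol) | COc1cc(CCCCCCCCCCCCCCc2cc(O)c(C)c(OC)c2)cc(O)c1C | intermediate
9 | 5,5'-(tetradecane-1,14-diyl)bis(3-methoxy-2-methylcyclohexa-2,5-diene-1,4-dione) | COC1=C(C)C(=O)C=C(CCCCCCCCCCCCCCC2=CC(=O)C(C)=C(OC)C2=O)C1=O | intermediate
10 | 1,1'-(tetradecane-1,14-diyl)bis(3-methoxy-4-methyl-7-oxabicyclo[4.1.0]hept-3-ene-2,5-dione), mixture of stereoisomers at the cis-fused oxirane carbons | COC1=C(C)C(=O)C2OC2(CCCCCCCCCCCCCCC23OC2C(=O)C(C)=C(OC)C3=O)C1=O | intermediate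
11 | 3,3'-(tetradecane-1,14-diyl)bis(2-hydroxy-5-methoxy-6-methylcyclohexa-2,5-diene-1,4-dione) | COC1=C(C)C(=O)C(O)=C(CCCCCCCCCCCCCCC2=C(O)C(=O)C(C)=C(OC)C2=O)C1=O | target

**Step count**
Total steps: 7. Longest linear sequence: 7 steps (1 to 11); aldehyde 4 enters at step 2.

**Steps most likely to fail**

Step 7. Under strong acid the oxirane may open with acyl migration and ring contraction, or the vinylogous methyl ester may be hydrolysed, instead of the clean loss of the oxirane proton. The fallback sets out from 9 and returns at 11 without passing through an epoxide. The single ring C–H of each quinone is brominated by addition of Br2 and loss of HBr (Br2, NaOAc, AcOH, rt). This should give 3,3'-(tetradecane-1,14-diyl)bis(2-bromo-5-methoxy-6-methylcyclohexa-2,5-diene-1,4-dione) F1. Aqueous NaOH in dioxane at rt should then replace bromide by hydroxide through addition–elimination. Bromide is a far better leaving group than methoxide, and the hydroxyquinone anion formed resists further attack. Acidification with dilute HCl should give 11.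

Step 6. Hydroperoxide or hydroxide may add at the methoxy-bearing ring carbon with loss of methoxide, and alkaline peroxide may cleave the ring once some hydroxyquinone anion has formed. The fallback sets out from 9 and returns at 11 under acidic, anhydrous conditions. Thiele–Winter acetoxylation (Ac2O, BF3·OEt2, rt) adds acetate to the only unsubstituted ring carbon and should give 1,14-bis(2,3,6-triacetoxy-5-methoxy-4-methylphenyl)tetradecane F2. Methanolysis of the six acetates (HCl, MeOH, reflux, under N2) should give 1,14-bis(2,3,6-trihydroxy-5-methoxy-4-methylphenyl)tetradecane F3. Stirring F3 in air is expected to oxidise each 1,2,4-triol to the 2-hydroxy-1,4-quinone, giving 11.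

Step 5. The lipophilic bis-phenol may not meet the water-soluble radical, so that only one ring is oxidised or phenoxyl radicals couple. Step 4 may also stop with one ring still a dimethyl ether. The fallback sets out from 7 and returns at 9 without thiolate or nitrosodisulfonate. Rieche formylation (Cl2CHOCH3, TiCl4, CH2Cl2, 0 °C) at the ring position ortho to the chain and para to a methoxy group should give 6,6'-(tetradecane-1,14-diyl)bis(2,4-dimethoxy-3-methylbenzaldehyde) F4. Baeyer–Villiger oxidation with aryl migration (mCPBA, CH2Cl2) should then give 1,14-bis(2-formyloxy-3,5-dimethoxy-4-methylphenyl)tetradecane F5. Methanolysis (K2CO3, MeOH) should give 6,6'-(tetradecane-1,14-diyl)bis(2,4-dimethoxy-3-methylphenol) F6. Oxidative demethylation of this para-methoxyphenol with (NH4)2Ce(NO3)6 in MeCN/H2O at 0 °C should give 9.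

**Further compounds**
F1 | step 7 | 3,3'-(tetradecane-1,14-diyl)bis(2-bromo-5-methoxy-6-methylcyclohexa-2,5-diene-1,4-dione) | COC1=C(C)C(=O)C(Br)=C(CCCCCCCCCCCCCCC2=C(Br)C(=O)C(C)=C(OC)C2=O)C1=O
F2 | step 6 | 1,14-bis(2,3,6-triacetoxy-5-methoxy-4-methylphenyl)tetradecane | CC(=O)Oc1c(OC(C)=O)c(C)c(OC)c(OC(C)=O)c1CCCCCCCCCCCCCCc1c(OC(C)=O)c(OC(C)=O)c(C)c(OC)c1OC(C)=O
F3 | step 6 | 1,14-bis(2,3,6-trihydroxy-5-methoxy-4-methylphenyl)tetradecane | COc1c(C)c(O)c(O)c(CCCCCCCCCCCCCCc2c(O)c(O)c(C)c(OC)c2O)c1O
F4 | step 5 | 6,6'-(tetradecane-1,14-diyl)bis(2,4-dimethoxy-3-methylbenzaldehyde) | O=Cc1c(OC)c(C)c(OC)cc1CCCCCCCCCCCCCCc1cc(OC)c(C)c(OC)c1C=O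
F5 | step 5 | 1,14-bis(2-formyloxy-3,5-dimethoxy-4-methylphenyl)tetradecane | O=COc1c(OC)c(C)c(OC)cc1CCCCCCCCCCCCCCc1cc(OC)c(C)c(OC)c1OC=O
F6 | step 5 | 6,6'-(tetradecane-1,14-diyl)bis(2,4-dimethoxy-3-methylphenol) | Oc1c(OC)c(C)c(OC)cc1CCCCCCCCCCCCCCc1cc(OC)c(C)c(OC)c1O
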